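The route rests on cutting the bond between the ketone carbon C1 of the nonanone chain and the 2,6-dioxygenated benzene ring, together with the neighbouring ring C–O bond. The key step exploits that C1 sits on a ring carbon flanked by two oxygen-bearing ring carbons: a carboxylic acid adds across a 3-alkoxybenzyne and delivers oxygen and acyl group to adjacent carbons in one operation. Its precursors are a 9-arylnonanoic acid whose guaiacyl phenol is benzylated and an ortho-silylaryl triflate carrying a benzyloxy group, so that a single hydrogenolysis then removes both benzyl groups.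

Key step: step 4

Remark on stereochemistry: the target has no stereocentre and no stereogenic double bond, so no enantiocontrol is needed and only the constitution is built.
Remark on precursor design: the aryne oxygen carries benzyl instead of methyl, because a methyl ether there would have to be cleaved beside the guaiacyl methyl ether that must stay, and the chelated 2-hydroxy ketone makes that cleavage sluggish.
Assumption on supply: the alkenoate, the aryl bromide and 2-bromoresorcinol used as starting materials are taken as catalogue compounds.

Step 1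
Reactants: 1 methyl non-8-enoate; 2 1-(benzyloxy)-4-bromo-2-methoxybenzene
Product: 5 9-[4-(benzyloxy)-3-methoxyphenyl]nonanoic acid, via alkylborane 3 (not isolated), via methyl ester 4 (not isolated)
Conditions: 9-BBN, THF, 0 °C to rt; then 2, PdCl2(dppf) (cat.), 3 M aq NaOH, THF, 65 °C; then MeOH, more aq NaOH, 50 °C; HCl, acid–base extraction
Reagents that add atoms: sodium hydroxide (aqueous), [Na+].[OH-]
Why: Anti-Markovnikov hydroboration of the terminal alkene followed by B-alkyl Suzuki–Miyaura coupling should form the aryl–C9 bond, and the hydroxide already present should complete the ester saponification in the same flask while the benzyl ether stays untouched.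

Step 2
Reactants: 6 2-bromobenzene-1,3-diol
Product: 7 3-(benzyloxy)-2-bromophenol
Conditions: BnBr (0.5 equiv), K2CO3, acetone, reflux
Reagents that add atoms: benzyl bromide, BrCc1ccccc1
Why: Williamson ether synthesis on the symmetrical diol used in excess should favour the mono-ether statistically, with the unreacted diol recovered by chromatography.

Step 3
Reactants: 7 3-(benzyloxy)-2-bromophenol
Product: 10 3-(benzyloxy)-2-(trimethylsilyl)phenyl trifluoromethanesulfonate, via aryl silyl ether 8 (not isolated), via lithium silylphenoxide 9 (not isolated)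
Conditions: HMDS, 80 °C, then volatiles removed; n-BuLi, THF, −95 to −78 °C; Tf2O, −95 to −78 °C; aq NaHCO3
Reagents that add atoms: hexamethyldisilazane, C[Si](C)(C)N[Si](C)(C)C; trifluoromethanesulfonic anhydride, O=S(=O)(OS(=O)(=O)C(F)(F)F)C(F)(F)F
Why: O-silylation, bromine–lithium exchange and retro-Brook rearrangement (anionic 1,3-shift of silicon from oxygen to carbon) should place the trimethylsilyl group between the two oxygens, and the lithium phenoxide so released is trapped as the triflate; exchange at this temperature should outrun benzylic deprotonation.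

Step 4
Reactants: 5 9-[4-(benzyloxy)-3-methoxyphenyl]nonanoic acid; 10 3-(benzyloxy)-2-(trimethylsilyl)phenyl trifluoromethanesulfonate
Product: 13 1-[2-(benzyloxy)-6-hydroxyphenyl]-9-[4-(benzyloxy)-3-methoxyphenyl]nonan-1-one, via benzyloxybenzyne 11 (not isolated), via metalated aryl ester 12 (not isolated)
Conditions: 10 (1.5 equiv), CsF (4 equiv), THF, 125 °C, sealed tube
Reagents that add atoms: none
Why: Fluoride removes the trimethylsilyl group of 10 and triflate departs, giving 3-(benzyloxy)benzyne 11; the caesium carboxylate of 5 adds through oxygen to the aryne carbon remote from the benzyloxy group, which puts the aryl anion of 12 on the carbon next to that group. The anion attacks the ester carbonyl through a strained benzoxetene-type adduct that opens to the phenoxide of the ortho-hydroxyaryl ketone, so the acyl group ends between the new oxygen and the benzyloxy group. The closest known reaction type is the fluoride-induced σ-insertion of arynes into the C–O bond of carboxylic acids, related to aryne acyl-alkylation. No ring is closed and no stereocentre is created. The step needs regioselective oxygen attack, secured by the inductive and ring-distorting effect of the 3-alkoxy substituent, and acyl migration in preference to protonation of the aryl anion, favoured by the high temperature and the aprotic medium.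

Step 5
Reactants: 13 1-[2-(benzyloxy)-6-hydroxyphenyl]-9-[4-(benzyloxy)-3-methoxyphenyl]nonan-1-one
Product: 14 1-(2,6-dihydroxyphenyl)-9-(4-hydroxy-3-methoxyphenyl)nonan-1-one
Conditions: H2 (1 atm), 10% Pd/C, EtOAc, rt
Reagents that add atoms: none
Why: Catalytic hydrogenolysis should cleave both aryl benzyl ethers, while the methyl ether is inert and the hydrogen-bonded, electron-rich aryl ketone should be reduced far more slowly in neutral ethyl acetate.

Compound list
1 | methyl non-8-enoate | C=CCCCCCCC(=O)OC | starting material
2 | 1-(benzyloxy)-4-bromo-2-methoxybenzene | COc1cc(Br)ccc1OCc1ccccc1 | starting material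
3 | methyl 9-(9-borabicyclo[3.3.1]nonan-9-yl)nonanoate | COC(=O)CCCCCCCCB1C2CCCC1CCC2 | intermediate
4 | methyl 9-[4-(benzyloxy)-3-methoxyphenyl]nonanoate | COC(=O)CCCCCCCCc1ccc(OCc2ccccc2)c(OC)c1 | intermediate
5 | 9-[4-(benzyloxy)-3-methoxyphenyl]nonanoic acid | OC(=O)CCCCCCCCc1ccc(OCc2ccccc2)c(OC)c1 | intermediate
6 | 2-bromobenzene-1,3-diol (2-bromoresorcinol) | Oc1cccc(O)c1Br | starting material
7 | 3-(benzyloxy)-2-bromophenol | Oc1cccc(OCc2ccccc2)c1Br | intermediate
8 | [3-(benzyloxy)-2-bromophenoxy]trimethylsilane | C[Si](C)(C)Oc1cccc(OCc2ccccc2)c1Br | intermediate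
9 | lithium 3-(benzyloxy)-2-(trimethylsilyl)phenoxide | [Li+].[O-]c1cccc(OCc2ccccc2)c1[Si](C)(C)C | intermediate
10 | 3-(benzyloxy)-2-(trimethylsilyl)phenyl trifluoromethanesulfonate | C[Si](C)(C)c1c(OCc2ccccc2)cccc1OS(=O)(=O)C(F)(F)F | intermediate
11 | 3-(benzyloxy)benzyne (1-(benzyloxy)-2,3-didehydrobenzene) | C1#CC(OCc2ccccc2)=CC=C1 | intermediate
12 | caesium 2-(benzyloxy)-6-{9-[4-(benzyloxy)-3-methoxyphenyl]nonanoyloxy}benzen-1-ide | [Cs+].O=C(CCCCCCCCc1ccc(OCc2ccccc2)c(OC)c1)Oc1cccc(OCc2ccccc2)[c-]1 | intermediate
13 | 1-[2-(benzyloxy)-6-hydroxyphenyl]-9-[4-(benzyloxy)-3-methoxyphenyl]nonan-1-one | COc1cc(CCCCCCCCC(=O)c2c(O)cccc2OCc2ccccc2)ccc1OCc1ccccc1 | intermediate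
14 | 1-(2,6-dihydroxyphenyl)-9-(4-hydroxy-3-methoxyphenyl)nonan-1-one | COc1cc(CCCCCCCCC(=O)c2c(O)cccc2O)ccc1O | target

Total step count: 5. Longest linear sequence: 4 steps (6 → 7 → 10 → 13 → 14); the acid branch (1 + 2 → 5) joins at step 4.

Steps most likely to fail, riskiest first:

Step 4. The aryl anion formed after carboxylate addition may be protonated before it reaches the ester carbonyl, so that material stops at the aryl ester. The liberated phenoxide may also be arylated by a second aryne. The fallback sets out from 5, with 6 as the second component, and comes back to the route at 14. Acid 5 is converted with carbonyldiimidazole and N,O-dimethylhydroxylamine hydrochloride into the Weinreb amide 9-[4-(benzyloxy)-3-methoxyphenyl]-N-methoxy-N-methylnonanamide F1. Diol 6 is benzylated on both oxygens (excess BnBr, K2CO3, DMF) to 1,3-bis(benzyloxy)-2-bromobenzene F2. Bromine–lithium exchange (n-BuLi, THF, −78 °C) gives [2,6-bis(benzyloxy)phenyl]lithium F3, which adds to F1 to give 1-[2,6-bis(benzyloxy)phenyl]-9-[4-(benzyloxy)-3-methoxyphenyl]nonan-1-one F4 after aqueous NH4Cl. Hydrogenolysis of the three benzyl ethers (H2, Pd/C, EtOAc) then gives 14.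

Step 3. Butyllithium may remove a benzylic proton of the ether, with Wittig rearrangement following, in competition with bromine–lithium exchange. The silyl shift may also remain incomplete, so that phenol lacking the ring silicon is triflated. The fallback sets out from 6 and comes back at 10; it introduces the benzyl group only after all organolithium chemistry, and it also bypasses the statistical benzylation of step 2. Diol 6 is silylated on both oxygens with HMDS to 2-bromo-1,3-bis(trimethylsilyloxy)benzene F5. n-BuLi at −78 °C triggers exchange and migration of one silyl group to carbon, giving lithium 2-(trimethylsilyl)-3-(trimethylsilyloxy)phenoxide F6, in which the two oxygens are now different. Tf2O traps it as 2-(trimethylsilyl)-3-(trimethylsilyloxy)phenyl trifluoromethanesulfonate F7. Mild methanolysis (MeOH, cat. PPTS) frees 3-hydroxy-2-(trimethylsilyl)phenyl trifluoromethanesulfonate F8. Mitsunobu etherification with benzyl alcohol (PPh3, DIAD, THF, 0 °C) gives 10; neutral conditions are chosen because carbonate bases could set off silyl migration and triflate loss from the free phenoxide.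

Step 5. The aryl ketone may be over-reduced to the benzylic alcohol or methylene, or hydrogenolysis may stall at the hindered benzyl ether ortho to the ketone. The fallback sets out from 13 and comes back at 14 without new intermediates. Non-reductive cleavage of both benzyl ethers with BCl3 and pentamethylbenzene as cation scavenger in CH2Cl2 at −78 °C should leave the ketone and, at this temperature, the guaiacyl methyl ether untouched.

Further compounds
F1 | step 4 | 9-[4-(benzyloxy)-3-methoxyphenyl]-N-methoxy-N-methylnonanamide | CON(C)C(=O)CCCCCCCCc1ccc(OCc2ccccc2)c(OC)c1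
F2 | step 4 | 1,3-bis(benzyloxy)-2-bromobenzene | Brc1c(OCc2ccccc2)cccc1OCc1ccccc1
F3 | step 4 | [2,6-bis(benzyloxy)phenyl]lithium | [Li]c1c(OCc2ccccc2)cccc1OCc1ccccc1
F4 | step 4 | 1-[2,6-bis(benzyloxy)phenyl]-9-[4-(benzyloxy)-3-methoxyphenyl]nonan-1-one | COc1cc(CCCCCCCCC(=O)c2c(OCc3ccccc3)cccc2OCc2ccccc2)ccc1OCc1ccccc1
F5 | step 3 | 2-bromo-1,3-bis(trimethylsilyloxy)benzene | C[Si](C)(C)Oc1cccc(O[Si](C)(C)C)c1Br
F6 | step 3 | lithium 2-(trimethylsilyl)-3-(trimethylsilyloxy)phenoxide | [Li+].[O-]c1cccc(O[Si](C)(C)C)c1[Si](C)(C)C
F7 | step 3 | 2-(trimethylsilyl)-3-(trimethylsilyloxy)phenyl trifluoromethanesulfonate | C[Si](C)(C)Oc1cccc(OS(=O)(=O)C(F)(F)F)c1[Si](C)(C)C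
F8 | step 3 | 3-hydroxy-2-(trimethylsilyl)phenyl trifluoromethanesulfonate | Oc1cccc(OS(=O)(=O)C(F)(F)F)c1[Si](C)(C)C
F0 | step 5 | none | none
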